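**Retrosynthetic overview**

1. Ring numbering: C1 carries the isopropyl group, the oxirane is C3–C4, CH2OH sits on C8, the ketones are C9 and C14, the methyl is on C12 and the carbinol is C13. The plan rests on the ring-cis (7Z) C7=C8 enone alkene of the 14-membered carbocycle C1–C14, with H on C7 and CH2OH on C8 on the same side, which is the outcome of a syn addition to a C7≡C8 ring alkyne.
2. Target ⇒ (C13 desilylation; copper hydride conjugate reduction of a C7≡C8–C9(=O) ynone with formaldehyde capture; C9 oxidation) ⇒ 14-membered cycloalkyne.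
3. Cycloalkyne ⇒ ring-closing alkyne metathesis of an acyclic diyne with two methyl-capped alkynes (forms C7≡C8).
4. Diyne ⇒ aldol condensation (C1=C2) of an epoxy aldehyde (C2–C7, from nerol by asymmetric epoxidation) with an α-silyloxy isobutyl ketone (C8–C14; C12 from (R)-citronellic acid, C13 by auxiliary-controlled enolate hydroxylation).
5. Ring order: oxirane first (step 1), 14-membered carbocycle second (step 18).

Key step: step 18

Assumption: the C9 carbinol made in step 13 forms as both epimers and is carried as the mixture, written without a descriptor, because C9 becomes a ketone in step 20. Macrocycle names use the ring numbering given above.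

**Step 1**
Reactants: 1 nerol
Product: 2 [(2S,3R)-3-methyl-3-(4-methylpent-3-en-1-yl)oxiran-2-yl]methanol
Conditions: Ti(OiPr)4 (cat.), L-(+)-diethyl tartrate (cat.), t-BuOOH, 4 Å MS, CH2Cl2, −20 °C
Reagents that add atoms: tert-butyl hydroperoxide, CC(C)(C)OO
Why: Katsuki–Sharpless asymmetric epoxidation touches only the allylic alcohol alkene, copies the cis relation of CH2OH and side chain from the Z olefin, and with L-(+)-tartrate delivers oxygen to the face that gives the (2S,3R) oxirane (the facial sense that converts geraniol into its (2S,3S) epoxide), which sets ring C3 (S) and C4 (R).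

**Step 2**
Reactants: 2 (2S,3R)-epoxy alcohol
Product: 3 tert-butyldimethyl{[(2S,3R)-3-methyl-3-(4-methylpent-3-en-1-yl)oxiran-2-yl]methoxy}silane
Conditions: TBSCl, imidazole, DMF, 0 °C → rt
Reagents that add atoms: tert-butyldimethylsilyl chloride, CC(C)(C)[Si](C)(C)Cl
Why: Imidazole-promoted O-silylation masks the primary hydroxyl so that the basic homologation and alkylation steps cannot trigger epoxide migration.

**Step 3**
Reactants: 3 silyl ether
Product: 5 3-[(2R,3S)-3-{[(tert-butyldimethylsilyl)oxy]methyl}-2-methyloxiran-2-yl]propanal, via secondary ozonide 4 (not isolated)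
Conditions: O3, CH2Cl2, −78 °C; then PPh3, −78 °C → rt
Reagents that add atoms: ozone, [O-][O+]=O
Why: Ozonolysis with reductive work-up cleaves the only alkene present and leaves the oxirane and the silyl ether untouched.

**Step 4**
Reactants: 5 aldehyde
Product: 6 {[(2S,3R)-3-(but-3-yn-1-yl)-3-methyloxiran-2-yl]methoxy}(tert-butyl)dimethylsilane
Conditions: dimethyl (1-diazo-2-oxopropyl)phosphonate, K2CO3, MeOH, 0 °C → rt
Reagents that add atoms: dimethyl (1-diazo-2-oxopropyl)phosphonate, COP(=O)(OC)C(=[N+]=[N-])C(C)=O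
Why: Seyferth–Gilbert homologation in its Ohira–Bestmann form converts the aldehyde into the terminal alkyne under carbonate conditions mild enough for the oxirane and the silyl ether.

**Step 5**
Reactants: 6 terminal alkyne
Product: 8 tert-butyldimethyl{[(2S,3R)-3-methyl-3-(pent-3-yn-1-yl)oxiran-2-yl]methoxy}silane, via lithium acetylide 7 (not isolated)
Conditions: n-BuLi, THF/DMPU, −78 °C; then MeI, −78 °C → rt
Reagents that add atoms: iodomethane, CI
Why: Acetylide alkylation installs the methyl cap that alkyne metathesis needs, and the acetylide cannot reach the oxirane intramolecularly because only a four-membered ring would result.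

**Step 6**
Reactants: 8 methyl-capped alkyne
Product: 9 [(2S,3R)-3-methyl-3-(pent-3-yn-1-yl)oxiran-2-yl]methanol
Conditions: TBAF, THF, 0 °C
Reagents that add atoms: none
Why: Fluoride desilylation frees the primary alcohol at low temperature without epoxide migration.

**Step 7**
Reactants: 9 epoxy alcohol
Product: 10 (2R,3R)-3-methyl-3-(pent-3-yn-1-yl)oxirane-2-carbaldehyde
Conditions: Dess–Martin periodinane, NaHCO3, CH2Cl2, 0 °C → rt
Reagents that add atoms: none
Why: Buffered Dess–Martin oxidation gives the epoxy aldehyde without acid-induced oxirane opening, and the oxirane C–H is not epimerisable (the descriptor changes to 2R only because CHO outranks the ring carbon).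

**Step 8**
Reactants: 11 (R)-citronellic acid; 12 (4S)-4-benzyl-1,3-oxazolidin-2-one
Product: 14 (4S)-4-benzyl-3-[(3R)-3,7-dimethyloct-6-enoyl]-1,3-oxazolidin-2-one, via mixed pivalic anhydride 13 (not isolated)
Conditions: PivCl, Et3N, THF, −20 °C; then 12, LiCl, −20 °C → rt
Reagents that add atoms: none
Why: Mixed-anhydride N-acylation of the oxazolidinone attaches the auxiliary without touching the C12 methyl stereocentre (R, from the chiral pool).

**Step 9**
Reactants: 14 N-acyl oxazolidinone
Product: 16 (4S)-4-benzyl-3-[(2S,3R)-2-hydroxy-3,7-dimethyloct-6-enoyl]-1,3-oxazolidin-2-one, via sodium enolate 15 (not isolated)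
Conditions: NaHMDS, THF, −78 °C; 2-(benzenesulfonyl)-3-phenyloxaziridine, −78 °C; camphorsulfonic acid quench
Reagents that add atoms: 2-(benzenesulfonyl)-3-phenyloxaziridine, O=S(=O)(c1ccccc1)N1OC1c1ccccc1
Why: Auxiliary-controlled enolate hydroxylation (Evans imide, sulfonyloxaziridine as oxygen donor): the chelated Z sodium enolate is attacked on the face opposite the benzyl group, which sets ring C13 as S irrespective of the neighbouring C12 centre.

**Step 10**
Reactants: 16 α-hydroxy imide
Product: 17 (2S,3R)-2-hydroxy-N-methoxy-N,3,7-trimethyloct-6-enamide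
Conditions: MeNH(OMe)·HCl, AlMe3, CH2Cl2, −10 °C → rt; Rochelle salt work-up
Reagents that add atoms: N,O-dimethylhydroxylamine hydrochloride, CNOC.Cl
Why: Aluminium amide transamination to the Weinreb amide is directed to the exocyclic carbonyl by the neighbouring aluminium alkoxide and releases the auxiliary without epimerising C13.

**Step 11**
Reactants: 17 α-hydroxy Weinreb amide
Product: 18 (2S,3R)-2-[(tert-butyldimethylsilyl)oxy]-N-methoxy-N,3,7-trimethyloct-6-enamide
Conditions: TBSOTf, 2,6-lutidine, CH2Cl2, −78 → 0 °C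
Reagents that add atoms: tert-butyldimethylsilyl trifluoromethanesulfonate, CC(C)(C)[Si](C)(C)OS(=O)(=O)C(F)(F)F
Why: Silyl triflate silylation protects the hindered secondary C13 hydroxyl as the robust ether that is kept until the last step.

**Step 12**
Reactants: 18 silyloxy Weinreb amide
Product: 20 (2S,3R)-2-[(tert-butyldimethylsilyl)oxy]-N-methoxy-N,3-dimethyl-6-oxohexanamide, via secondary ozonide 19 (not isolated)
Conditions: O3, CH2Cl2, −78 °C; then PPh3, −78 °C → rt
Reagents that add atoms: ozone, [O-][O+]=O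
Why: Ozonolysis with reductive work-up cleaves the only alkene to unveil the C9 aldehyde while amide and silyl ether are inert.

**Step 13**
Reactants: 20 aldehyde; 21 1-propynylmagnesium bromide
Product: 22 (2S,3R)-2-[(tert-butyldimethylsilyl)oxy]-6-hydroxy-N-methoxy-N,3-dimethylnon-7-ynamide (both C6 epimers; C6 is ring C9)
Conditions: THF, −78 → −40 °C; aqueous work-up
Reagents that add atoms: none
Why: Grignard addition of the alkynyl reagent is chemoselective for the aldehyde because the hindered Weinreb amide does not react at this temperature, and no control is needed at the new carbinol since it is oxidised later.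

**Step 14**
Reactants: 22 propargylic alcohol
Product: 23 (2S,3R)-2-[(tert-butyldimethylsilyl)oxy]-N-methoxy-N,3-dimethyl-6-[(triethylsilyl)oxy]non-7-ynamide
Conditions: TESCl, imidazole, CH2Cl2, 0 °C
Reagents that add atoms: chlorotriethylsilane, CC[Si](Cl)(CC)CC
Why: O-Silylation with the more labile triethylsilyl group allows C9 to be unmasked later in the presence of the C13 tert-butyldimethylsilyl ether.

**Step 15**
Reactants: 23 Weinreb amide; 24 isobutylmagnesium bromide
Product: 25 (5S,6R)-5-[(tert-butyldimethylsilyl)oxy]-2,6-dimethyl-9-[(triethylsilyl)oxy]dodec-10-yn-4-one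
Conditions: THF, 0 °C; aqueous work-up
Reagents that add atoms: none
Why: Weinreb ketone synthesis stops at the ketone because the chelated tetrahedral adduct survives until work-up, and the non-basic conditions leave the C13 centre intact.

**Step 16**
Reactants: 25 isobutyl ketone; 10 epoxy aldehyde
Product: 27 (4S,5R)-4-[(tert-butyldimethylsilyl)oxy]-1-hydroxy-5-methyl-1-[(2S,3R)-3-methyl-3-(pent-3-yn-1-yl)oxiran-2-yl]-2-(propan-2-yl)-8-[(triethylsilyl)oxy]undec-9-yn-3-one (diastereomers at C1 and C2 of the chain), via lithium enolate 26 (not isolated)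
Conditions: LDA, THF, −78 °C; then 10, −78 °C; AcOH quench at −78 °C
Reagents that add atoms: none
Why: Kinetic lithium enolate aldol addition: LDA removes a proton from the isobutyl CH2 and not from the hindered silyloxy-bearing C13–H, the enolate adds to the reactive epoxy aldehyde, the two new centres are mixtures that the next step erases, and the cold quench avoids epoxide migration.

**Step 17**
Reactants: 27 aldol adduct
Product: 29 (1E,4S,5R)-4-[(tert-butyldimethylsilyl)oxy]-5-methyl-1-[(2S,3R)-3-methyl-3-(pent-3-yn-1-yl)oxiran-2-yl]-2-(propan-2-yl)-8-[(triethylsilyl)oxy]undec-1-en-9-yn-3-one, via mesylate 28 (not isolated)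
Conditions: MsCl, Et3N, CH2Cl2, 0 °C; then DBU, 0 °C → rt
Reagents that add atoms: none
Why: Mesylation and E1cB elimination (aldol condensation) give the conjugated enone with C3 trans to the C14 acyl group and cis to the isopropyl group (1E), the geometry normally preferred in condensation products of α-branched carbonyl compounds.

**Step 18**
Reactants: 29 acyclic diyne epoxy enone
Product: 30 (1E,3S,4R,12R,13S)-13-[(tert-butyldimethylsilyl)oxy]-3,4-epoxy-4,12-dimethyl-1-(propan-2-yl)-9-[(triethylsilyl)oxy]cyclotetradec-1-en-7-yn-14-one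
Conditions: [Mo(≡C–C6H4-4-OMe)(OSiPh3)3] (10 mol%), 5 Å MS, toluene (2 mM), rt → 60 °C
Reagents that add atoms: none
Why: The molybdenum alkylidyne adds to one methyl-capped alkyne in a [2+2] sense to a metallacyclobutadiene, cycloreverts to put the metal on the substrate, and then repeats the sequence intramolecularly with the second alkyne, releasing but-2-yne that the 5 Å sieves absorb so the equilibrium is pulled to the ring. The closest known reaction type is ring-closing alkyne metathesis of bis(methyl-capped) diynes with silanolate-ligated molybdenum alkylidynes in macrocycle synthesis. The 14-membered carbocycle is closed by macrocyclisation of an α,ω-diyne at high dilution, forming the endocyclic C7≡C8 bond, and a ring of this size accommodates the linear C6–C7≡C8–C9 unit. No stereocentre is created and no alkene geometry is at stake, so C3, C4, C12, C13 and the 1E enone pass through unchanged. The step needs alkyne-over-alkene chemoselectivity and tolerance of ketone, oxirane and silyl ethers, which this catalyst class provides because the alkylidyne does not engage olefins and the silanolate ligands temper the Lewis acidity at molybdenum. Closure over oligomerisation is favoured by dilution and by the E-enone and cis-oxirane, which act as turn elements between the two alkyne-bearing arms.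

**Step 19**
Reactants: 30 cycloalkyne
Product: 31 (1E,3S,4R,12R,13S)-13-[(tert-butyldimethylsilyl)oxy]-3,4-epoxy-9-hydroxy-4,12-dimethyl-1-(propan-2-yl)cyclotetradec-1-en-7-yn-14-one
Conditions: HF·pyridine, pyridine, THF, 0 °C
Reagents that add atoms: none
Why: Selective desilylation: the triethylsilyl ether is cleaved much faster than the hindered tert-butyldimethylsilyl ether, and the pyridine buffer protects the oxirane.

**Step 20**
Reactants: 31 propargylic alcohol
Product: 32 (1E,3S,4R,12R,13S)-13-[(tert-butyldimethylsilyl)oxy]-3,4-epoxy-4,12-dimethyl-1-(propan-2-yl)cyclotetradec-1-en-7-yne-9,14-dione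
Conditions: Dess–Martin periodinane, NaHCO3, CH2Cl2, 0 °C
Reagents that add atoms: none
Why: Buffered Dess–Martin oxidation of the propargylic alcohol gives the ynone and merges the two C9 epimers into one compound.

**Step 21**
Reactants: 32 cyclic ynone
Product: 34 (1E,3S,4R,7Z,12R,13S)-13-[(tert-butyldimethylsilyl)oxy]-3,4-epoxy-8-(hydroxymethyl)-4,12-dimethyl-1-(propan-2-yl)cyclotetradeca-1,7-diene-9,14-dione, via copper allenolate 33 (not isolated)
Conditions: [(Ph3P)CuH]6 (1.1 equiv Cu–H), toluene/THF, −40 °C; then monomeric CH2O in THF (from paraformaldehyde), −78 → −40 °C; aq NH4Cl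
Reagents that add atoms: formaldehyde, C=O
Why: Copper hydride reductive aldol: the phosphine-ligated Cu–H transfers hydride to C7 of the ynone, which is more electrophilic and far less hindered than the α-isopropyl C1=C2 enone, and the ring-bound copper allenolate adds to formaldehyde at C8 from the side of the C7 hydrogen (anti to C6), the sense seen in reductive aldols of alkynones and alkynoates, so that H and CH2OH end up cis and the alkene is 7Z.

**Step 22**
Reactants: 34 silyl-protected hydroxymethyl enone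
Product: 35 (1E,3S,4R,7Z,12R,13S)-3,4-epoxy-13-hydroxy-8-(hydroxymethyl)-4,12-dimethyl-1-(propan-2-yl)cyclotetradeca-1,7-diene-9,14-dione (CNP0251075.1)
Conditions: HF·pyridine, pyridine, THF, 0 °C → rt
Reagents that add atoms: none
Why: Buffered fluoride desilylation removes the last silyl ether under non-basic conditions, which avoids epimerisation at C13, retro-aldol loss of the hydroxymethyl group and opening of the oxirane.

**Compound list**

1 | nerol, (2Z)-3,7-dimethylocta-2,6-dien-1-ol | CC(C)=CCC/C(C)=C\CO | starting material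
2 | [(2S,3R)-3-methyl-3-(4-methylpent-3-en-1-yl)oxiran-2-yl]methanol | OC[C@@H]1O[C@]1(C)CCC=C(C)C | intermediate
3 | tert-butyldimethyl{[(2S,3R)-3-methyl-3-(4-methylpent-3-en-1-yl)oxiran-2-yl]methoxy}silane | CC(C)(C)[Si](C)(C)OC[C@@H]1O[C@]1(C)CCC=C(C)C | intermediate
4 | secondary ozonide of 3 (5,5-dimethyl-1,2,4-trioxolan-3-yl at the chain end) | CC(C)(C)[Si](C)(C)OC[C@@H]1O[C@]1(C)CCC2OOC(C)(C)O2 | intermediate
5 | 3-[(2R,3S)-3-{[(tert-butyldimethylsilyl)oxy]methyl}-2-methyloxiran-2-yl]propanal | CC(C)(C)[Si](C)(C)OC[C@@H]1O[C@]1(C)CCC=O | intermediate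
6 | {[(2S,3R)-3-(but-3-yn-1-yl)-3-methyloxiran-2-yl]methoxy}(tert-butyl)dimethylsilane | CC(C)(C)[Si](C)(C)OC[C@@H]1O[C@]1(C)CCC#C | intermediate
7 | lithium acetylide of 6 | CC(C)(C)[Si](C)(C)OC[C@@H]1O[C@]1(C)CCC#C[Li] | intermediate
8 | tert-butyldimethyl{[(2S,3R)-3-methyl-3-(pent-3-yn-1-yl)oxiran-2-yl]methoxy}silane | CC(C)(C)[Si](C)(C)OC[C@@H]1O[C@]1(C)CCC#CC | intermediate
9 | [(2S,3R)-3-methyl-3-(pent-3-yn-1-yl)oxiran-2-yl]methanol | OC[C@@H]1O[C@]1(C)CCC#CC | intermediate
10 | (2R,3R)-3-methyl-3-(pent-3-yn-1-yl)oxirane-2-carbaldehyde | O=C[C@@H]1O[C@]1(C)CCC#CC | intermediate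
11 | (R)-citronellic acid, (3R)-3,7-dimethyloct-6-enoic acid | CC(C)=CCC[C@@H](C)CC(O)=O | starting material
12 | (4S)-4-benzyl-1,3-oxazolidin-2-one | O=C1N[C@@H](Cc2ccccc2)CO1 | starting material
13 | (3R)-3,7-dimethyloct-6-enoic pivalic anhydride | CC(C)=CCC[C@@H](C)CC(=O)OC(=O)C(C)(C)C | intermediate
14 | (4S)-4-benzyl-3-[(3R)-3,7-dimethyloct-6-enoyl]-1,3-oxazolidin-2-one | CC(C)=CCC[C@@H](C)CC(=O)N1[C@@H](Cc2ccccc2)COC1=O | intermediate
15 | sodium (Z)-enolate of 14 | CC(C)=CCC[C@@H](C)/C=C(\O[Na])N1[C@@H](Cc2ccccc2)COC1=O | intermediate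
16 | (4S)-4-benzyl-3-[(2S,3R)-2-hydroxy-3,7-dimethyloct-6-enoyl]-1,3-oxazolidin-2-one | CC(C)=CCC[C@@H](C)[C@H](O)C(=O)N1[C@@H](Cc2ccccc2)COC1=O | intermediate
17 | (2S,3R)-2-hydroxy-N-methoxy-N,3,7-trimethyloct-6-enamide | CC(C)=CCC[C@@H](C)[C@H](O)C(=O)N(C)OC | intermediate
18 | (2S,3R)-2-[(tert-butyldimethylsilyl)oxy]-N-methoxy-N,3,7-trimethyloct-6-enamide | CC(C)=CCC[C@@H](C)[C@H](O[Si](C)(C)C(C)(C)C)C(=O)N(C)OC | intermediate
19 | secondary ozonide of 18 | CC1(C)OOC(CC[C@@H](C)[C@H](O[Si](C)(C)C(C)(C)C)C(=O)N(C)OC)O1 | intermediate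
20 | (2S,3R)-2-[(tert-butyldimethylsilyl)oxy]-N-methoxy-N,3-dimethyl-6-oxohexanamide | O=CCC[C@@H](C)[C@H](O[Si](C)(C)C(C)(C)C)C(=O)N(C)OC | intermediate
21 | 1-propynylmagnesium bromide | CC#C[Mg]Br | starting material
22 | (2S,3R)-2-[(tert-butyldimethylsilyl)oxy]-6-hydroxy-N-methoxy-N,3-dimethylnon-7-ynamide (C6 epimers) | CC#CC(O)CC[C@@H](C)[C@H](O[Si](C)(C)C(C)(C)C)C(=O)N(C)OC | intermediate
23 | (2S,3R)-2-[(tert-butyldimethylsilyl)oxy]-N-methoxy-N,3-dimethyl-6-[(triethylsilyl)oxy]non-7-ynamide (C6 epimers) | CC#CC(O[Si](CC)(CC)CC)CC[C@@H](C)[C@H](O[Si](C)(C)C(C)(C)C)C(=O)N(C)OC | intermediate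
24 | isobutylmagnesium bromide | CC(C)C[Mg]Br | starting material
25 | (5S,6R)-5-[(tert-butyldimethylsilyl)oxy]-2,6-dimethyl-9-[(triethylsilyl)oxy]dodec-10-yn-4-one (C9 epimers) | CC#CC(O[Si](CC)(CC)CC)CC[C@@H](C)[C@H](O[Si](C)(C)C(C)(C)C)C(=O)CC(C)C | intermediate
26 | lithium enolate of 25 (C3=C4 enolate of the chain) | CC#CC(O[Si](CC)(CC)CC)CC[C@@H](C)[C@H](O[Si](C)(C)C(C)(C)C)C(O[Li])=CC(C)C | intermediate
27 | (4S,5R)-4-[(tert-butyldimethylsilyl)oxy]-1-hydroxy-5-methyl-1-[(2S,3R)-3-methyl-3-(pent-3-yn-1-yl)oxiran-2-yl]-2-(propan-2-yl)-8-[(triethylsilyl)oxy]undec-9-yn-3-one (diastereomers at C1, C2, C8) | CC(C)C(C(O)[C@@H]1O[C@]1(C)CCC#CC)C(=O)[C@@H](O[Si](C)(C)C(C)(C)C)[C@H](C)CCC(O[Si](CC)(CC)CC)C#CC | intermediate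
28 | C1 methanesulfonate of 27 | CC(C)C(C(OS(C)(=O)=O)[C@@H]1O[C@]1(C)CCC#CC)C(=O)[C@@H](O[Si](C)(C)C(C)(C)C)[C@H](C)CCC(O[Si](CC)(CC)CC)C#CC | intermediate
29 | (1E,4S,5R)-4-[(tert-butyldimethylsilyl)oxy]-5-methyl-1-[(2S,3R)-3-methyl-3-(pent-3-yn-1-yl)oxiran-2-yl]-2-(propan-2-yl)-8-[(triethylsilyl)oxy]undec-1-en-9-yn-3-one (C8 epimers) | CC(C)/C(=C\[C@@H]1O[C@]1(C)CCC#CC)C(=O)[C@@H](O[Si](C)(C)C(C)(C)C)[C@H](C)CCC(O[Si](CC)(CC)CC)C#CC | intermediate
30 | (1E,3S,4R,12R,13S)-13-[(tert-butyldimethylsilyl)oxy]-3,4-epoxy-4,12-dimethyl-1-(propan-2-yl)-9-[(triethylsilyl)oxy]cyclotetradec-1-en-7-yn-14-one (C9 epimers) | CC(C)/C1=C\[C@@H]2O[C@]2(C)CCC#CC(O[Si](CC)(CC)CC)CC[C@@H](C)[C@H](O[Si](C)(C)C(C)(C)C)C1=O | intermediate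
31 | (1E,3S,4R,12R,13S)-13-[(tert-butyldimethylsilyl)oxy]-3,4-epoxy-9-hydroxy-4,12-dimethyl-1-(propan-2-yl)cyclotetradec-1-en-7-yn-14-one (C9 epimers) | CC(C)/C1=C\[C@@H]2O[C@]2(C)CCC#CC(O)CC[C@@H](C)[C@H](O[Si](C)(C)C(C)(C)C)C1=O | intermediate
32 | (1E,3S,4R,12R,13S)-13-[(tert-butyldimethylsilyl)oxy]-3,4-epoxy-4,12-dimethyl-1-(propan-2-yl)cyclotetradec-1-en-7-yne-9,14-dione | CC(C)/C1=C\[C@@H]2O[C@]2(C)CCC#CC(=O)CC[C@@H](C)[C@H](O[Si](C)(C)C(C)(C)C)C1=O | intermediate
33 | copper(I) allenolate of 32 (C7=C8=C9–O–Cu in the ring) | CC(C)/C1=C\[C@@H]2O[C@]2(C)CCC=C=C(O[Cu])CC[C@@H](C)[C@H](O[Si](C)(C)C(C)(C)C)C1=O | intermediate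
34 | (1E,3S,4R,7Z,12R,13S)-13-[(tert-butyldimethylsilyl)oxy]-3,4-epoxy-8-(hydroxymethyl)-4,12-dimethyl-1-(propan-2-yl)cyclotetradeca-1,7-diene-9,14-dione | CC(C)/C1=C\[C@@H]2O[C@]2(C)CC/C=C(/CO)C(=O)CC[C@@H](C)[C@H](O[Si](C)(C)C(C)(C)C)C1=O | intermediate
35 | (1E,3S,4R,7Z,12R,13S)-3,4-epoxy-13-hydroxy-8-(hydroxymethyl)-4,12-dimethyl-1-(propan-2-yl)cyclotetradeca-1,7-diene-9,14-dione (CNP0251075.1) | CC(C)/C1=C\[C@@H]2O[C@]2(C)CC/C=C(/CO)C(=O)CC[C@@H](C)[C@H](O)C1=O | target

**Step count**

Total: 22 steps (7 for the epoxy aldehyde, 8 for the ketone, 7 from fragment union to the target).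
Longest linear sequence: 15 steps (steps 8–22, from (R)-citronellic acid).

**Steps most likely to fail, with fallbacks**

1. Step 21. The copper allenolate may be protonated before it meets formaldehyde, may be captured on the C6 side (7E alkene), or hydride may also be delivered to C2 of the epoxy enone with opening of the oxirane. The fallback sets out from 32 and returns at 34. Ynone 32 is treated with the complex of diisobutylaluminium hydride and HMPA in THF at 0 °C (hydroalumination of the ynone, syn addition with aluminium on C8), which should give the C8-diisobutylaluminio enone F1 with the C7 hydrogen and the metal cis. F1 is exposed in the same flask to monomeric formaldehyde, and C–C bond formation with retention at C8 followed by aqueous tartrate work-up gives 34. In this variant the 7Z geometry comes from the syn hydrometalation of the ring alkyne and a C-bound metal, not from the face on which an O-bound allenolate is captured.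

2. Step 18. Intermolecular metathesis to acyclic oligomers may outrun closure if the rigid E-enone and cis-oxirane segment resists folding, or the conjugated ketone and oxirane may tie up the molybdenum centre. The fallback sets out from 27 and returns at 30. The C2 hydroxyl of aldol adduct 27 is capped (TMSCl, imidazole, CH2Cl2) to give the trimethylsilyl ether F2. Ring-closing alkyne metathesis of F2 under the conditions of step 18 closes the ring while C1 and C2 are still sp3, so the chain is more flexible and the ketone is not conjugated, giving the cycloalkyne F3. Citric acid in MeOH at 0 °C removes only the trimethylsilyl group and gives the ring β-hydroxy ketone F4. Mesylation (MsCl, Et3N, CH2Cl2, 0 °C) gives the mesylate F5, which is not isolated, and DBU then forms the C1=C2 enone inside the ring and delivers 30.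

3. Step 17 (with the aldol of step 16). The E1cB elimination may give a mixture of enone geometries, or the amine base may epimerise C13. The fallback sets out from 23 and returns at 29. Weinreb amide 23 is used to acylate lithiated diethyl (2-methylpropyl)phosphonate (n-BuLi, THF, −78 °C, two equivalents of the anion), giving the β-keto phosphonate F6. Horner–Wadsworth–Emmons olefination of F6 with epoxy aldehyde 10 (Ba(OH)2, wet THF, rt) forms the C1=C2 bond directly and returns to 29, with the acyl group trans to C3 as is usual for α-substituted keto phosphonates and without a strongly basic elimination next to C13.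

**Further compounds**

F1 | step 21 | (1E,3S,4R,12R,13S)-13-[(tert-butyldimethylsilyl)oxy]-8-(diisobutylalumanyl)-3,4-epoxy-4,12-dimethyl-1-(propan-2-yl)cyclotetradeca-1,7-diene-9,14-dione (C7–H and Al cis) | CC(C)/C1=C\[C@@H]2O[C@]2(C)CC/C=C(/[Al](CC(C)C)CC(C)C)C(=O)CC[C@@H](C)[C@H](O[Si](C)(C)C(C)(C)C)C1=O
F2 | step 18 | C1 trimethylsilyl ether of aldol adduct 27 | CC(C)C(C(O[Si](C)(C)C)[C@@H]1O[C@]1(C)CCC#CC)C(=O)[C@@H](O[Si](C)(C)C(C)(C)C)[C@H](C)CCC(O[Si](CC)(CC)CC)C#CC
F3 | step 18 | (3S,4R,12R,13S)-13-[(tert-butyldimethylsilyl)oxy]-3,4-epoxy-4,12-dimethyl-1-(propan-2-yl)-9-[(triethylsilyl)oxy]-2-[(trimethylsilyl)oxy]cyclotetradec-7-yn-14-one | CC(C)C1C(O[Si](C)(C)C)[C@@H]2O[C@]2(C)CCC#CC(O[Si](CC)(CC)CC)CC[C@@H](C)[C@H](O[Si](C)(C)C(C)(C)C)C1=O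
F4 | step 18 | (3S,4R,12R,13S)-13-[(tert-butyldimethylsilyl)oxy]-3,4-epoxy-2-hydroxy-4,12-dimethyl-1-(propan-2-yl)-9-[(triethylsilyl)oxy]cyclotetradec-7-yn-14-one | CC(C)C1C(O)[C@@H]2O[C@]2(C)CCC#CC(O[Si](CC)(CC)CC)CC[C@@H](C)[C@H](O[Si](C)(C)C(C)(C)C)C1=O
F5 | step 18 | C2 methanesulfonate of F4 | CC(C)C1C(OS(C)(=O)=O)[C@@H]2O[C@]2(C)CCC#CC(O[Si](CC)(CC)CC)CC[C@@H](C)[C@H](O[Si](C)(C)C(C)(C)C)C1=O
F6 | step 17 | diethyl {(5S,6R)-5-[(tert-butyldimethylsilyl)oxy]-2,6-dimethyl-4-oxo-9-[(triethylsilyl)oxy]dodec-10-yn-3-yl}phosphonate | CCOP(=O)(OCC)C(C(C)C)C(=O)[C@@H](O[Si](C)(C)C(C)(C)C)[C@H](C)CCC(O[Si](CC)(CC)CC)C#CC
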